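A flask cannot turn over more substrate than it has solid reagent for, if each turnover takes one unit of it, and Anna starts from that: the solid is a reactant, so its charge must count. Ben doubts it. Their quarrel concerns this flask and these two runs.

| flask | left-handed substrate | right-handed substrate | solid reagent | precatalyst | added ligand | remark | time |
|---|---|---|---|---|---|---|---|
| Thursday's | 14 mM | 14 mM | 21 mM | 0.29 mM | 0.91 mM | run made earlier |  |
| Saturday's | 14 mM | 14 mM | 84 mM | 0.29 mM | 0.91 mM | run made earlier |  |
| flask | 14 mM | 14 mM | 42.0 mM | 0.29 mM | 0.91 mM |  | 4.0 h |

| run | time / h | left-handed substrate / % | right-handed substrate / % |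
|---|---|---|---|
| Thursday's | 0.250 | 47.5 | 48.3 |
| Thursday's | 0.833 | 41.8 | 48.5 |
| Thursday's | 1.33 | 35.1 | 48.3 |
| Thursday's | 2.00 | 26.7 | 46.8 |
| Thursday's | 3.00 | 14.5 | 45.1 |
| Thursday's | 4.00 | 8.6 | 42.3 |
| Saturday's | 0.667 | 43.7 | 50.2 |
| Saturday's | 1.33 | 34.5 | 47.0 |
| Saturday's | 2.00 | 26.6 | 47.6 |
| Saturday's | 2.50 | 19.6 | 46.3 |
| Saturday's | 3.00 | 14.9 | 42.9 |
| Saturday's | 4.00 | 9.8 | 42.2 |

(readings scatter by 1 percentage point)

- free catalyst is single-handed; left-handed substrate and right-handed substrate are mirror images of each other, charged as a racemate, each of them at the stated concentration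
- as a solid, counted per litre of solution: solid reagent
- at the start none of the solid reagent is in solution
- an excess is below zero if the other one leads

- part of the left-handed substrate and right-handed substrate charged together that has reacted at 4.0 h
- excess of left-handed product over right-handed product in the product at 4.0 h
- excess of right-handed substrate over left-handed substrate among what is left of the two at 4.0 h

Anna holds that the pace follows the charge, as for any reactant of order one. The flask has twice Thursday's solid, so after 2.00 h its left-handed substrate should stand where Thursday's stood at 4.00 h, at 8.6%.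

Ben holds that the charge does not enter the pace at all. Saturday had 4.00 times Thursday's charge, yet by 2.00 h it had lost 1.00 times as much left-handed substrate, as far as the readings show. Anna answers that Saturday may have met some other brake, and that the flask's own charge is untested.

Ben therefore reckons what a run needs. He averages the part reacted at 4.00 h over both runs and multiplies it by the substrate charged, which gives 13.6 mM. This is the solid bill, the solid reagent a run takes by that time, one unit per substrate reacted. Thursday's 21 mM exceeded it, and so does the flask's 42.0 mM. Ben commits to the same curve and to 48.6% reacted. At one unit per substrate reacted, a charge under the bill caps the reacted part at that charge divided by the substrate charged.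

The forecast sides with Ben, “Rate is therefore independent of solid loading”, and gives 48.6% reacted, 68% product excess and 64.2% substrate excess.

The flask gives 50.3% reacted, 68.9% product excess and 69.4% substrate excess, and its left-handed substrate stands at 26.1% after 2.00 h, above Anna's 8.6%.

    coupling partner + catalyst intermediate A → free catalyst + left-handed product (k = 3.13 L mol⁻¹ s⁻¹)
    coupling partner + catalyst intermediate B → free catalyst + right-handed product (k = 1.37 L mol⁻¹ s⁻¹)
    free catalyst + added ligand ⇌ idle complex (K = 1700 L mol⁻¹, k = 1.11 L mol⁻¹ s⁻¹)
    solid reagent ⇌ coupling partner, rate k4*(cs4 - [coupling partner]) while solid is left; crystals form when [coupling partner] > cs4 (solubility = 5.50 mM, k = 4.75 × 10⁻⁴ s⁻¹)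
    free catalyst + left-handed substrate ⇌ catalyst intermediate A (K = 220 L mol⁻¹, k = 77.4 L mol⁻¹ s⁻¹)
    free catalyst + right-handed substrate ⇌ catalyst intermediate B (K = 44.1 L mol⁻¹, k = 27.5 L mol⁻¹ s⁻¹)
    precatalyst → free catalyst (k = 9.57 × 10⁻⁴ s⁻¹)

At 1.66 h in the flask, coupling partner, the dissolved form of the solid reagent, is made, each step taken net, 1.06 times as fast as it is used. After 2.00 h it stands at 2.99 mM, below its solubility of 5.5 mM, and while solid is left the dissolving rate is proportional to that gap, with no term for the solid's amount. Counting solid and dissolved reagent together, the flask has lost 14.0 mM of its 42.0 mM by 4.00 h, against a bill of 13.6 mM. Anna's region lies under the bill: in the same flask with 10 mM charged, the solid is the limiting reagent, it stands at 0% at 4.00 h, the cap is 35.7%, and the part reacted is 35.3%.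

Readings and results are simulated on assumed constants.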